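**Retrosynthetic overview**

1. Target 15 ⇐ 3-bromo-5,6,7,8-tetramethoxyflavone 14, by C3–O coupling with methanol as the last step.
2. The route rests on one feature: C3 of ring C is a single carbon lying between C2 (bound to O1 and the phenyl ring B) and the C4 carbonyl. Ring C is therefore the furan ring of a 2-phenylbenzofuran-3-ol with one carbon pushed into its C2–C3 bond, so 14 ⇐ silyl ether 10 + CBr2 from bromoform 11 (new flavone bonds C2–C3 and C3–C4, five- to six-membered ring).
3. 10 ⇐ benzofuranone 9 ⇐ aryloxy(phenyl)acetic acid 7 (Friedel–Crafts closure at the only C–H of ring A) ⇐ phenol 4 + bromoester 5.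
4. 4 ⇐ 1,2,3,4-tetramethoxybenzene 1 by ortho-lithiation, borylation and oxidation.
5. Ring order: ring A and the phenyl ring are bought; the furanone ring closes in step 4 and is enlarged to the pyranone ring C in step 6.

Key step: step 6

Assumption: compounds 5, 6, 7, 8, 9 and 12 are racemic and are drawn without stereodescriptors; the target has no stereocentre, and the one carbon stereocentre made in step 2 becomes sp2 in step 5.

**Route**

Step 1
Reactants: 1 1,2,3,4-tetramethoxybenzene
Product: 4 2,3,4,5-tetramethoxyphenol, via aryllithium 2 (not isolated), via dimethyl arylboronate 3 (not isolated)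
Conditions: n-BuLi, TMEDA, THF, 0 °C; B(OMe)3, −78 °C → rt; then 30% H2O2, AcOH, 0 °C → rt
Reagents that add atoms: hydrogen peroxide, OO (oxygen of the phenol 4); n-butyllithium, [Li]CCCC (lithium of 2); trimethyl borate, COB(OC)OC (boron and two methoxy groups of 3)
Why: Methoxy-directed ortho-lithiation (the two ring C–H positions are equivalent by symmetry), borylation and oxidative boron-to-oxygen aryl migration form the standard arene-to-phenol sequence, and the mildly acidic peroxide medium should spare the electron-rich phenol from over-oxidation.

Step 2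
Reactants: 4 2,3,4,5-tetramethoxyphenol; 5 methyl 2-bromo-2-phenylacetate (racemic)
Product: 6 methyl 2-phenyl-2-(2,3,4,5-tetramethoxyphenoxy)acetate (racemic)
Conditions: K2CO3, acetone, reflux, N2
Reagents that add atoms: none
Why: Williamson ether synthesis, in which the phenoxide displaces the benzylic α-carbonyl bromide by SN2 with no elimination possible (no β-hydrogen); the new stereocentre forms as a racemate, which does not matter because it is planarised in step 5.

Step 3
Reactants: 6 methyl 2-phenyl-2-(2,3,4,5-tetramethoxyphenoxy)acetate
Product: 7 2-phenyl-2-(2,3,4,5-tetramethoxyphenoxy)acetic acid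
Conditions: LiOH·H2O, THF/MeOH/H2O, rt; then 1 M HCl
Reagents that add atoms: lithium hydroxide, [Li+].[OH-] (the hydroxide oxygen ends in the carboxyl group)
Why: Ordinary ester saponification by acyl–oxygen cleavage; the aryl methyl ethers and the aryl alkyl ether are inert to aqueous hydroxide at room temperature.

Step 4
Reactants: 7 2-phenyl-2-(2,3,4,5-tetramethoxyphenoxy)acetic acid
Product: 9 4,5,6,7-tetramethoxy-2-phenylbenzofuran-3(2H)-one, via mixed trifluoroacetic anhydride 8 (not isolated)
Conditions: (CF3CO)2O, CF3CO2H (cat.), CH2Cl2, 0 °C → rt, Ar; then aq. NaHCO3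
Reagents that add atoms: trifluoroacetic anhydride, O=C(OC(=O)C(F)(F)F)C(F)(F)F (trifluoroacetyl group of intermediate 8 only; none of its atoms remain in 9)
Why: Intramolecular Friedel–Crafts acylation through the mixed anhydride: the single free ring carbon is ortho to the aryloxy oxygen and to one methoxy group and para to another, so the five-membered ketone should close under mild acid, without a strong Lewis acid that could cleave methyl ethers or provoke decarbonylation, and the bicarbonate work-up also cleaves any enol trifluoroacetate.

Step 5
Reactants: 9 4,5,6,7-tetramethoxy-2-phenylbenzofuran-3(2H)-one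
Product: 10 tert-butyl[(4,5,6,7-tetramethoxy-2-phenylbenzofuran-3-yl)oxy]dimethylsilane
Conditions: TBSOTf, Et3N, CH2Cl2, 0 °C, Ar
Reagents that add atoms: tert-butyldimethylsilyl trifluoromethanesulfonate, CC(C)(C)[Si](C)(C)OS(=O)(=O)C(F)(F)F
Why: Silyl enol ether formation by soft enolisation: C2–H is acidified by the carbonyl, the ring oxygen and the phenyl group, and the enol is an aromatic benzofuran, so O-silylation should be fast; the tert-butyldimethylsilyl group is preferred to trimethylsilyl so that the ether can be purified and resists tert-butoxide in step 6.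

Step 6
Reactants: 10 tert-butyl[(4,5,6,7-tetramethoxy-2-phenylbenzofuran-3-yl)oxy]dimethylsilane; 11 bromoform
Product: 14 3-bromo-5,6,7,8-tetramethoxyflavone, via gem-dibromocyclopropane 12 (not isolated), via 4-silyloxyflavylium bromide 13 (not isolated)
Conditions: CHBr3 (2.5 equiv), KOtBu (4 equiv), hexane/toluene, −30 °C → rt, Ar
Reagents that add atoms: none
Why: Proposed new method: α-elimination of CHBr3 by KOtBu gives dibromocarbene, which as an electrophile should add [2+1] to the C2=C3 bond of 10 (the one alkene carrying two oxygen donors) and so close the three-membered ring of the cis-fused cyclopropane 12. Pushed by the O1 lone pair, the phenyl group and the silyloxy oxygen, 12 should undergo the allowed disrotatory two-electron opening with departure of the endo bromide, the only mode that keeps the emerging allyl cation cis inside the ring; the fusion bond (old C2–C3) breaks, so ring C arises by enlargement of the furan from five to six members (new flavone bonds C2–C3 and C3–C4) and not by closure of a chain, giving the aromatic flavylium ion 13. Removal of the silyl group from the C4 oxygen of 13 by tert-butoxide (or bromide) then unveils the carbonyl and leaves bromine on the inserted carbon. The closest known reaction types are the dihalocarbene one-carbon ring expansion of cyclic silyl enol ethers to 2-haloenones and the Ciamician–Dennstedt enlargement of indoles and benzofurans; their union on a 3-silyloxybenzofuran is untested. No stereocentre remains in 14; the two of 12 are necessarily cis by ring fusion and vanish on opening. The step needs the carbene to attack only C2=C3 and the silyl ether to outlast tert-butoxide until it has been cyclopropanated, which the doubly oxygenated alkene, the absence of any C–H on ring A, the unactivated phenyl ring, the bulky tert-butyldimethylsilyl group and the low temperature in a non-polar medium should secure.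

Step 7
Reactants: 14 3-bromo-5,6,7,8-tetramethoxyflavone
Product: 15 3,5,6,7,8-pentamethoxyflavone
Conditions: CuI (10 mol %), 3,4,7,8-tetramethyl-1,10-phenanthroline (20 mol %), Cs2CO3, CH3OH, toluene, 90 °C, sealed tube
Reagents that add atoms: methanol, CO
Why: Ullmann-type copper-catalysed C–O coupling: the electron-poor C3–Br bond of the α-bromoenone should add readily to the phenanthroline-ligated monovalent copper methoxide, and keeping methanol a minor component in toluene with a carbonate base holds free methoxide low to limit attack at C2.

**Compound list**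

1 | 1,2,3,4-tetramethoxybenzene | COc1ccc(OC)c(OC)c1OC | starting material
2 | (2,3,4,5-tetramethoxyphenyl)lithium | [Li]c1cc(OC)c(OC)c(OC)c1OC | intermediate
3 | dimethyl (2,3,4,5-tetramethoxyphenyl)boronate | COB(OC)c1cc(OC)c(OC)c(OC)c1OC | intermediate
4 | 2,3,4,5-tetramethoxyphenol | Oc1cc(OC)c(OC)c(OC)c1OC | intermediate
5 | methyl 2-bromo-2-phenylacetate (methyl α-bromophenylacetate, racemic) | COC(=O)C(Br)c1ccccc1 | starting material
6 | methyl 2-phenyl-2-(2,3,4,5-tetramethoxyphenoxy)acetate (racemic) | COC(=O)C(Oc1cc(OC)c(OC)c(OC)c1OC)c1ccccc1 | intermediate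
7 | 2-phenyl-2-(2,3,4,5-tetramethoxyphenoxy)acetic acid (racemic) | OC(=O)C(Oc1cc(OC)c(OC)c(OC)c1OC)c1ccccc1 | intermediate
8 | 2-phenyl-2-(2,3,4,5-tetramethoxyphenoxy)acetic trifluoroacetic anhydride (racemic) | O=C(OC(=O)C(F)(F)F)C(Oc1cc(OC)c(OC)c(OC)c1OC)c1ccccc1 | intermediate
9 | 4,5,6,7-tetramethoxy-2-phenylbenzofuran-3(2H)-one (racemic) | COc1c(OC)c(OC)c2C(=O)C(c3ccccc3)Oc2c1OC | intermediate
10 | tert-butyl[(4,5,6,7-tetramethoxy-2-phenylbenzofuran-3-yl)oxy]dimethylsilane | COc1c(OC)c(OC)c2c(O[Si](C)(C)C(C)(C)C)c(-c3ccccc3)oc2c1OC | intermediate
11 | bromoform | BrC(Br)Br | starting material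
12 | 1,1-dibromo-6b-(tert-butyldimethylsilyloxy)-3,4,5,6-tetramethoxy-1a-phenyl-1a,6b-dihydro-1H-cyclopropa[b]benzofuran (CBr2 bridging the former furan C2 and C3; cis-fused, racemic) | COc1c(OC)c(OC)c2c(c1OC)OC1(c3ccccc3)C(Br)(Br)C21O[Si](C)(C)C(C)(C)C | intermediate
13 | 3-bromo-4-(tert-butyldimethylsilyloxy)-5,6,7,8-tetramethoxy-2-phenylchromenylium bromide | COc1c(OC)c(OC)c2c(O[Si](C)(C)C(C)(C)C)c(Br)c(-c3ccccc3)[o+]c2c1OC.[Br-] | intermediate
14 | 3-bromo-5,6,7,8-tetramethoxyflavone | COc1c(OC)c(OC)c2c(=O)c(Br)c(-c3ccccc3)oc2c1OC | intermediate
15 | 3,5,6,7,8-pentamethoxyflavone | COc1c(OC)c(OC)c2c(=O)c(OC)c(-c3ccccc3)oc2c1OC | target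

**Step count**

Total: 7 steps. Longest linear sequence: 7 steps (1 → 15); 5 and 11 are used as bought.

**Steps most likely to fail**

Step 6. The silyl ether may be cleaved by tert-butoxide before the carbene is captured, and the free enolate may then be C-alkylated by the carbene without ring growth. The crowded tetrasubstituted alkene may also capture the carbene too slowly, or excess base may degrade the bromochromone once formed. The fallback uses known chemistry only; it sets out from phenol 4 and comes back at the target 15. Direct ortho C-acylation of 4 at its only free ring carbon with methoxyacetic acid in BF3·OEt2 (70–80 °C) should give 1-(2-hydroxy-3,4,5,6-tetramethoxyphenyl)-2-methoxyethan-1-one F1. Allan–Robinson condensation of F1 with benzoic anhydride and PhCO2Na at about 180 °C, followed by brief KOH/EtOH treatment, should then build ring C with the 3-methoxy group already in place and deliver 15.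

Step 7. Methoxide may add in conjugate fashion at C2 of the bromochromone, leading to opening of the pyranone or contraction to a benzofuranone, and reductive loss of bromine may compete with C–O bond formation. The fallback sets out from 14 and comes back at 15 without an alkoxide nucleophile at the coupling stage. Miyaura borylation (Pd(dppf)Cl2, bis(pinacolato)diboron, KOAc, dioxane, 80 °C) should give 5,6,7,8-tetramethoxy-2-phenyl-3-(4,4,5,5-tetramethyl-1,3,2-dioxaborolan-2-yl)-4H-chromen-4-one F2. Oxidation (30% H2O2, pH 7 phosphate buffer, THF, 0 °C → rt) should give 3-hydroxy-5,6,7,8-tetramethoxyflavone F3. O-Methylation of F3 (CH3I, K2CO3, acetone, reflux) should give 15.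

Step 4. The activated acyl species may lose carbon monoxide to a stabilised oxocarbenium ion instead of acylating the ring, acid may cleave the methyl ether next to the new carbonyl, and the product may be oxidised by air at C2 during basic work-up. The fallback sets out from phenol 4 and comes back at benzofuranone 9, forming the aryl–carbonyl bond first and the ring C–O bond last. Ortho C-acylation of 4 with phenylacetic acid in BF3·OEt2 (70–80 °C) should give 1-(2-hydroxy-3,4,5,6-tetramethoxyphenyl)-2-phenylethan-1-one F4. α-Bromination with phenyltrimethylammonium tribromide (THF, 0 °C → rt; ring A has no free position) should give 2-bromo-1-(2-hydroxy-3,4,5,6-tetramethoxyphenyl)-2-phenylethan-1-one F5. Intramolecular O-alkylation of F5 (K2CO3, acetone, rt, Ar) should close the furanone to 9.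

**Further compounds**

F1 | step 6 | 1-(2-hydroxy-3,4,5,6-tetramethoxyphenyl)-2-methoxyethan-1-one | COCC(=O)c1c(O)c(OC)c(OC)c(OC)c1OC
F2 | step 7 | 5,6,7,8-tetramethoxy-2-phenyl-3-(4,4,5,5-tetramethyl-1,3,2-dioxaborolan-2-yl)-4H-chromen-4-one | COc1c(OC)c(OC)c2c(=O)c(B3OC(C)(C)C(C)(C)O3)c(-c3ccccc3)oc2c1OC
F3 | step 7 | 3-hydroxy-5,6,7,8-tetramethoxyflavone | COc1c(OC)c(OC)c2c(=O)c(O)c(-c3ccccc3)oc2c1OC
F4 | step 4 | 1-(2-hydroxy-3,4,5,6-tetramethoxyphenyl)-2-phenylethan-1-one | O=C(Cc1ccccc1)c1c(O)c(OC)c(OC)c(OC)c1OC
F5 | step 4 | 2-bromo-1-(2-hydroxy-3,4,5,6-tetramethoxyphenyl)-2-phenylethan-1-one (racemic) | O=C(C(Br)c1ccccc1)c1c(O)c(OC)c(OC)c(OC)c1OC
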